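**Retrosynthetic overview**

1. Labels: ring A is the benzoate ring. Ring B carries C1' (ether oxygen to ring A), C2' (O-prenyl), C3' (H), C4' (OMe), C5' (C-prenyl) and C6' (CH2OH). The plan rests on ring B having oxygen at C1', C2' and C4' and carbon substituents only at C5' and C6': C1'–C4' is a tetraoxygenated butadiene and C5'–C6' an alkyne.
2. Target 22 ⇒ silyl ether 21 ⇒ benzylic bromide 19 + isobutenylboronate 20 (C5'–CH2/CH= bond) ⇒ aldehyde 17 ⇒ phenol 16 (O-prenylation at C2').
3. 16 ⇒ Diels–Alder benzannulation across C1'–C6' and C4'–C5': diene 10 (C1'–C4', already bound to ring A through the C1' oxygen) + ynal 13 (C5', C6').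
4. 10 ⇒ acylketene acetal 9 ⇒ aryloxyacetic acid 6 + 1,1-dimethoxyethene 7; 6 ⇒ methyl 2,6-dihydroxybenzoate 1, prenyl bromide 2 and methyl bromoacetate 4; 13 ⇒ but-2-yne-1,4-diol 11.
5. Ring order: ring A is bought; ring B is the only ring made (step 8), after the diaryl ether C–O bond is in place.

Key step: step 8

Remark: the target has no stereocentre, so the only geometric element to control is the Z enol ether of diene 10.

**Route**

Step 1
Reactants: 1 methyl 2,6-dihydroxybenzoate; 2 prenyl bromide (1-bromo-3-methylbut-2-ene)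
Product: 3 methyl 2-hydroxy-6-[(3-methylbut-2-en-1-yl)oxy]benzoate
Conditions: 2 (1.05 equiv), K2CO3, acetone, 23→40 °C
Reagents that add atoms: none
Why: Williamson ether synthesis with one equivalent of the allylic bromide should stop at the mono-ether, because the remaining phenol is then locked in a strong hydrogen bond to the ester carbonyl and reacts far more slowly.

Step 2
Reactants: 3 methyl 2-hydroxy-6-[(3-methylbut-2-en-1-yl)oxy]benzoate; 4 methyl bromoacetate
Product: 5 methyl 2-(2-methoxy-2-oxoethoxy)-6-[(3-methylbut-2-en-1-yl)oxy]benzoate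
Conditions: 4, K2CO3, DMF, 50 °C
Reagents that add atoms: none
Why: Williamson alkylation of the chelated phenoxide with the reactive α-bromo ester should proceed cleanly in a dipolar aprotic solvent, K2CO3 being too weak a base to cause Dieckmann-type closure onto the ring A ester.

Step 3
Reactants: 5 methyl 2-(2-methoxy-2-oxoethoxy)-6-[(3-methylbut-2-en-1-yl)oxy]benzoate
Product: 6 {2-(methoxycarbonyl)-3-[(3-methylbut-2-en-1-yl)oxy]phenoxy}acetic acid
Conditions: LiOH (1.2 equiv), THF/H2O, 0 °C; then cold 1 M HCl to pH 3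
Reagents that add atoms: lithium hydroxide, [Li+].[OH-]
Why: Ester saponification should be selective because hydroxide attacks the unhindered, inductively activated aryloxyacetate ester far faster than the benzoate ester, which is shielded by two ortho substituents.

Step 4
Reactants: 6 {2-(methoxycarbonyl)-3-[(3-methylbut-2-en-1-yl)oxy]phenoxy}acetic acid; 7 1,1-dimethoxyethene
Product: 9 methyl 2-[(4,4-dimethoxy-2-oxobut-3-en-1-yl)oxy]-6-[(3-methylbut-2-en-1-yl)oxy]benzoate, via aryloxyacetyl chloride 8 (not isolated)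
Conditions: Me2C=C(Cl)NMe2 (1.0 equiv), CH2Cl2, 0→23 °C; then 7 (2.5 equiv), Et2O, 0→23 °C; filtration through basic alumina
Reagents that add atoms: 1-chloro-N,N,2-trimethylprop-1-en-1-amine, CC(C)=C(Cl)N(C)C (supplies the chlorine of 8; no atom of it remains in 9)
Why: The α-chloroenamine makes the acid chloride under neutral conditions that spare the prenyl ether, and C-acylation of the ketene acetal followed by proton loss should give the acylketene acetal, a known route to 4,4-dialkoxybut-3-en-2-ones, with the second equivalent of 7 taking up the HCl so that no amine is present to generate an aryloxyketene.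

Step 5
Reactants: 9 methyl 2-[(4,4-dimethoxy-2-oxobut-3-en-1-yl)oxy]-6-[(3-methylbut-2-en-1-yl)oxy]benzoate
Product: 10 methyl 2-{[(1Z)-4,4-dimethoxy-2-(trimethylsilyloxy)buta-1,3-dien-1-yl]oxy}-6-[(3-methylbut-2-en-1-yl)oxy]benzoate
Conditions: TMSOTf, Et3N, Et2O, 0 °C; salts removed under argon, used crude
Reagents that add atoms: trimethylsilyl trifluoromethanesulfonate, C[Si](C)(C)OS(=O)(=O)C(F)(F)F
Why: Soft enolisation (O-silylation of the vinylogous carbonate carbonyl, then deprotonation of the only enolisable position, the OCH2 group, by Et3N) is the standard silyl enol ether formation for silyloxydienes and avoids a metal enolate that could close onto the ring A ester, and the Z isomer is expected because the aryloxy group avoids allylic strain with the dimethoxyvinyl branch.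

Step 6
Reactants: 11 but-2-yne-1,4-diol
Product: 12 4-(tert-butyldimethylsilyloxy)but-2-yn-1-ol
Conditions: 11 (3 equiv), TBSCl (1 equiv), imidazole, DMF, 0→23 °C
Reagents that add atoms: tert-butyldimethylsilyl chloride, CC(C)(C)[Si](C)(C)Cl
Why: Statistical monosilylation of a symmetrical diol used in excess should give mainly the mono-silyl ether, the unreacted water-soluble diol being washed out.

Step 7
Reactants: 12 4-(tert-butyldimethylsilyloxy)but-2-yn-1-ol
Product: 13 4-(tert-butyldimethylsilyloxy)but-2-ynal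
Conditions: Dess–Martin periodinane, CH2Cl2, 0→23 °C
Reagents that add atoms: none
Why: Dess–Martin oxidation of a primary propargylic alcohol should stop cleanly at the ynal under near-neutral conditions that leave the silyl ether intact.

Step 8
Reactants: 10 methyl 2-{[(1Z)-4,4-dimethoxy-2-(trimethylsilyloxy)buta-1,3-dien-1-yl]oxy}-6-[(3-methylbut-2-en-1-yl)oxy]benzoate; 13 4-(tert-butyldimethylsilyloxy)but-2-ynal
Product: 16 methyl 2-{2-[(tert-butyldimethylsilyloxy)methyl]-3-formyl-6-hydroxy-4-methoxyphenoxy}-6-[(3-methylbut-2-en-1-yl)oxy]benzoate, via cyclohexadiene cycloadduct 14 (not isolated), via aryl trimethylsilyl ether 15 (not isolated)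
Conditions: 10 (1.3 equiv), toluene, 23→60 °C; then K2CO3 (cat.), MeOH, 0 °C
Reagents that add atoms: none
Why: A thermal, asynchronous [4+2] cycloaddition should join the electron-rich diene to the ynal: C1', made nucleophilic by the C2' silyloxy group and vinylogously by the two C4' ketene acetal oxygens, bonds to the alkyne carbon β to the formyl group (future C6'), and C4' bonds to the α-carbon (future C5'), giving cyclohexa-2,5-diene 14. The closest known reaction type is the Diels–Alder benzannulation of 1,1-dialkoxy-3-silyloxybutadienes, including 4-alkoxy congeners, with acetylenic carbonyl dienophiles followed by aromatising loss of alcohol. Ring B, the only ring formed, is closed by this intermolecular cycloaddition, which makes the C1'–C6' and C4'–C5' bonds in one operation with the C1'–O bond to ring A already present. Aromatisation can take one course only, 1,4-loss of methanol from C4' and C1'–H (on heating or under the methanolic K2CO3 that also cleaves the aryl trimethylsilyl ether, either order leading to 16), so C1' keeps the aryloxy group, C4' one methoxy group and C2' emerges as the only free phenol; the sp3 centre at C1' of 14 is transient and no stereocentre remains. The step needs regioselectivity, which rests on three oxygen donors acting on C1' against one weakly donating aryloxy group acting on C4' and on the polarisation of the alkyne by the formyl group, and chemoselectivity, which rests on the absence of any Lewis acid (no addition to the aldehyde carbonyl) and on the stability of the alkyl TBS ether and the hindered ester to K2CO3/MeOH. The Z enol ether geometry keeps the aryloxy group on the outside of the diene, so the s-cis conformer needed for cycloaddition is reachable.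

Step 9
Reactants: 16 methyl 2-{2-[(tert-butyldimethylsilyloxy)methyl]-3-formyl-6-hydroxy-4-methoxyphenoxy}-6-[(3-methylbut-2-en-1-yl)oxy]benzoate; 2 prenyl bromide
Product: 17 methyl 2-{2-[(tert-butyldimethylsilyloxy)methyl]-3-formyl-4-methoxy-6-[(3-methylbut-2-en-1-yl)oxy]phenoxy}-6-[(3-methylbut-2-en-1-yl)oxy]benzoate
Conditions: 2, K2CO3, DMF, 23 °C
Reagents that add atoms: none
Why: Williamson etherification of the only phenol, which is acidified by the para formyl group, should be fast at room temperature under conditions that leave the aldehyde, the silyl ether and the ester untouched.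

Step 10
Reactants: 17 methyl 2-{2-[(tert-butyldimethylsilyloxy)methyl]-3-formyl-4-methoxy-6-[(3-methylbut-2-en-1-yl)oxy]phenoxy}-6-[(3-methylbut-2-en-1-yl)oxy]benzoate
Product: 18 methyl 2-{2-[(tert-butyldimethylsilyloxy)methyl]-3-(hydroxymethyl)-4-methoxy-6-[(3-methylbut-2-en-1-yl)oxy]phenoxy}-6-[(3-methylbut-2-en-1-yl)oxy]benzoate
Conditions: NaBH4, THF/MeOH, 0 °C; aq NH4Cl
Reagents that add atoms: none
Why: Borohydride reduction is chemoselective for the aldehyde over the doubly ortho-substituted methyl ester, and the low temperature with a buffered quench should keep the silyl group from moving between the two benzylic oxygens.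

Step 11
Reactants: 18 methyl 2-{2-[(tert-butyldimethylsilyloxy)methyl]-3-(hydroxymethyl)-4-methoxy-6-[(3-methylbut-2-en-1-yl)oxy]phenoxy}-6-[(3-methylbut-2-en-1-yl)oxy]benzoate
Product: 19 methyl 2-{3-(bromomethyl)-2-[(tert-butyldimethylsilyloxy)methyl]-4-methoxy-6-[(3-methylbut-2-en-1-yl)oxy]phenoxy}-6-[(3-methylbut-2-en-1-yl)oxy]benzoate
Conditions: CBr4, PPh3, CH2Cl2, −20→0 °C; short plug of Et3N-deactivated silica, used at once
Reagents that add atoms: carbon tetrabromide, BrC(Br)(Br)Br
Why: The Appel reaction converts the primary benzylic alcohol into the bromide under neutral conditions by SN2 displacement of an alkoxyphosphonium ion, which avoids the acid that would ionise this electron-rich benzylic position.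

Step 12
Reactants: 19 methyl 2-{3-(bromomethyl)-2-[(tert-butyldimethylsilyloxy)methyl]-4-methoxy-6-[(3-methylbut-2-en-1-yl)oxy]phenoxy}-6-[(3-methylbut-2-en-1-yl)oxy]benzoate; 20 4,4,5,5-tetramethyl-2-(2-methylprop-1-en-1-yl)-1,3,2-dioxaborolane
Product: 21 methyl 2-{2-[(tert-butyldimethylsilyloxy)methyl]-4-methoxy-3-(3-methylbut-2-en-1-yl)-6-[(3-methylbut-2-en-1-yl)oxy]phenoxy}-6-[(3-methylbut-2-en-1-yl)oxy]benzoate
Conditions: 20 (1.5 equiv), Pd(PPh3)4 (5 mol %), K2CO3, THF/H2O, 50 °C
Reagents that add atoms: none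
Why: Suzuki–Miyaura coupling of an sp3 benzylic bromide with an alkenylboronate should work because oxidative addition of the benzylic C–Br bond to zerovalent palladium is fast, the benzylpalladium species has no β-hydrogen, and the symmetrical isobutenyl group raises no question of alkene geometry.

Step 13
Reactants: 21 methyl 2-{2-[(tert-butyldimethylsilyloxy)methyl]-4-methoxy-3-(3-methylbut-2-en-1-yl)-6-[(3-methylbut-2-en-1-yl)oxy]phenoxy}-6-[(3-methylbut-2-en-1-yl)oxy]benzoate
Product: 22 methyl 2-{2-(hydroxymethyl)-4-methoxy-3-(3-methylbut-2-en-1-yl)-6-[(3-methylbut-2-en-1-yl)oxy]phenoxy}-6-[(3-methylbut-2-en-1-yl)oxy]benzoate (target CNP0500611.0)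
Conditions: TBAF, AcOH (1:1), THF, 0→23 °C
Reagents that add atoms: none
Why: Fluoride-induced desilylation, buffered with acetic acid so that no free benzylic alkoxide can attack the neighbouring ester or aryl ether, should release the primary alcohol without touching the prenyl groups.

**Compound list**

1 | methyl 2,6-dihydroxybenzoate | COC(=O)c1c(O)cccc1O | starting material
2 | prenyl bromide (1-bromo-3-methylbut-2-ene) | CC(C)=CCBr | starting material
3 | methyl 2-hydroxy-6-[(3-methylbut-2-en-1-yl)oxy]benzoate | COC(=O)c1c(O)cccc1OCC=C(C)C | intermediate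
4 | methyl bromoacetate | COC(=O)CBr | starting material
5 | methyl 2-(2-methoxy-2-oxoethoxy)-6-[(3-methylbut-2-en-1-yl)oxy]benzoate | COC(=O)c1c(OCC=C(C)C)cccc1OCC(=O)OC | intermediate
6 | {2-(methoxycarbonyl)-3-[(3-methylbut-2-en-1-yl)oxy]phenoxy}acetic acid | COC(=O)c1c(OCC=C(C)C)cccc1OCC(=O)O | intermediate
7 | 1,1-dimethoxyethene | C=C(OC)OC | starting material
8 | {2-(methoxycarbonyl)-3-[(3-methylbut-2-en-1-yl)oxy]phenoxy}acetyl chloride (not isolated) | COC(=O)c1c(OCC=C(C)C)cccc1OCC(=O)Cl | intermediate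
9 | methyl 2-[(4,4-dimethoxy-2-oxobut-3-en-1-yl)oxy]-6-[(3-methylbut-2-en-1-yl)oxy]benzoate | COC(=O)c1c(OCC=C(C)C)cccc1OCC(=O)C=C(OC)OC | intermediate
10 | methyl 2-{[(1Z)-4,4-dimethoxy-2-(trimethylsilyloxy)buta-1,3-dien-1-yl]oxy}-6-[(3-methylbut-2-en-1-yl)oxy]benzoate | COC(=O)c1c(OCC=C(C)C)cccc1O/C=C(\O[Si](C)(C)C)C=C(OC)OC | intermediate
11 | but-2-yne-1,4-diol | OCC#CCO | starting material
12 | 4-(tert-butyldimethylsilyloxy)but-2-yn-1-ol | OCC#CCO[Si](C)(C)C(C)(C)C | intermediate
13 | 4-(tert-butyldimethylsilyloxy)but-2-ynal | O=CC#CCO[Si](C)(C)C(C)(C)C | intermediate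
14 | racemic methyl 2-{[6-[(tert-butyldimethylsilyloxy)methyl]-5-formyl-4,4-dimethoxy-2-(trimethylsilyloxy)cyclohexa-2,5-dien-1-yl]oxy}-6-[(3-methylbut-2-en-1-yl)oxy]benzoate (not isolated) | COC(=O)c1c(OCC=C(C)C)cccc1OC1C(O[Si](C)(C)C)=CC(OC)(OC)C(C=O)=C1CO[Si](C)(C)C(C)(C)C | intermediate
15 | methyl 2-{2-[(tert-butyldimethylsilyloxy)methyl]-3-formyl-4-methoxy-6-(trimethylsilyloxy)phenoxy}-6-[(3-methylbut-2-en-1-yl)oxy]benzoate (not isolated) | COC(=O)c1c(OCC=C(C)C)cccc1Oc1c(O[Si](C)(C)C)cc(OC)c(C=O)c1CO[Si](C)(C)C(C)(C)C | intermediate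
16 | methyl 2-{2-[(tert-butyldimethylsilyloxy)methyl]-3-formyl-6-hydroxy-4-methoxyphenoxy}-6-[(3-methylbut-2-en-1-yl)oxy]benzoate | COC(=O)c1c(OCC=C(C)C)cccc1Oc1c(O)cc(OC)c(C=O)c1CO[Si](C)(C)C(C)(C)C | intermediate
17 | methyl 2-{2-[(tert-butyldimethylsilyloxy)methyl]-3-formyl-4-methoxy-6-[(3-methylbut-2-en-1-yl)oxy]phenoxy}-6-[(3-methylbut-2-en-1-yl)oxy]benzoate | COC(=O)c1c(OCC=C(C)C)cccc1Oc1c(OCC=C(C)C)cc(OC)c(C=O)c1CO[Si](C)(C)C(C)(C)C | intermediate
18 | methyl 2-{2-[(tert-butyldimethylsilyloxy)methyl]-3-(hydroxymethyl)-4-methoxy-6-[(3-methylbut-2-en-1-yl)oxy]phenoxy}-6-[(3-methylbut-2-en-1-yl)oxy]benzoate | COC(=O)c1c(OCC=C(C)C)cccc1Oc1c(OCC=C(C)C)cc(OC)c(CO)c1CO[Si](C)(C)C(C)(C)C | intermediate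
19 | methyl 2-{3-(bromomethyl)-2-[(tert-butyldimethylsilyloxy)methyl]-4-methoxy-6-[(3-methylbut-2-en-1-yl)oxy]phenoxy}-6-[(3-methylbut-2-en-1-yl)oxy]benzoate | COC(=O)c1c(OCC=C(C)C)cccc1Oc1c(OCC=C(C)C)cc(OC)c(CBr)c1CO[Si](C)(C)C(C)(C)C | intermediate
20 | 4,4,5,5-tetramethyl-2-(2-methylprop-1-en-1-yl)-1,3,2-dioxaborolane | CC(C)=CB1OC(C)(C)C(C)(C)O1 | starting material
21 | methyl 2-{2-[(tert-butyldimethylsilyloxy)methyl]-4-methoxy-3-(3-methylbut-2-en-1-yl)-6-[(3-methylbut-2-en-1-yl)oxy]phenoxy}-6-[(3-methylbut-2-en-1-yl)oxy]benzoate | COC(=O)c1c(OCC=C(C)C)cccc1Oc1c(OCC=C(C)C)cc(OC)c(CC=C(C)C)c1CO[Si](C)(C)C(C)(C)C | intermediate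
22 | methyl 2-{2-(hydroxymethyl)-4-methoxy-3-(3-methylbut-2-en-1-yl)-6-[(3-methylbut-2-en-1-yl)oxy]phenoxy}-6-[(3-methylbut-2-en-1-yl)oxy]benzoate | COC(=O)c1c(OCC=C(C)C)cccc1Oc1c(OCC=C(C)C)cc(OC)c(CC=C(C)C)c1CO | target

**Step count and risks**

Total step count: 13.
Longest linear sequence: 11 steps (steps 1–5 and 8–13); the ynal branch (steps 6–7) is 2 steps.

Steps most likely to fail:

1. Step 8 (key cycloaddition). The ketene acetal diene may be lost to hydrolysis or silyl transfer before it adds to the disubstituted alkyne, or the aryloxy group at C1' may erode the orientation of addition. The fallback keeps the benzannulation but uses the sturdier 1-methoxy-1,3-bis(silyloxy)diene class and sorts the two ring B phenols afterwards through the formyl group; it sets out from phenol 3, also bypasses steps 4 and 5, and returns at 17. Phenol 3 would be alkylated with methyl 4-chloroacetoacetate (NaH, 2.2 equiv, THF) to methyl 4-{2-(methoxycarbonyl)-3-[(3-methylbut-2-en-1-yl)oxy]phenoxy}-3-oxobutanoate F1. TMSCl/Et3N would give methyl 4-aryloxy-3-(trimethylsilyloxy)but-2-enoate F2, and LiN(iPr)2/TMSCl at −78 °C with internal quench the 4-aryloxy-1-methoxy-1,3-bis(trimethylsilyloxy)buta-1,3-diene F3. Cycloaddition of F3 with 13 in toluene should give the mixed silyl ketal cycloadduct F4, which on K2CO3/MeOH loses methanol and both trimethylsilyl groups to give the C2',C4'-dihydroxy C5'-aldehyde F5. One equivalent of prenyl bromide 2 with K2CO3 should alkylate the non-chelated C2' phenol para to the formyl group to give the C2'-O-prenyl C4'-phenol F6, and MeI/K2CO3 then methylates the chelated C4' phenol to give 17.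

2. Step 11 (benzylic bromide). The bromide, activated by an ortho methoxy and a para prenyloxy group, may ionise, with ring closure by the neighbouring silyloxymethyl oxygen to a phthalan or with oligomerisation, before it can be coupled. The fallback masks the para oxygen donor as an ester during the benzylic chemistry; it sets out from phenol 16 and returns at 21. Phenol 16 would be acylated (pivaloyl chloride, Et3N, DMAP) to the C2' pivalate aldehyde F7, reduced (NaBH4) to the pivalate benzylic alcohol F8 and brominated (CBr4, PPh3) to the far less ionisable pivalate benzylic bromide F9. Coupling with 20 (Pd(PPh3)4, K2CO3) would give the C5'-prenyl pivalate F10, methanolysis (NaOMe, MeOH) the C5'-prenyl C2'-phenol F11, and O-prenylation with 2 (K2CO3, DMF) gives 21.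

3. Step 12 (sp3–sp2 coupling). Slow transmetalation would let solvolysis of the bromide in the basic aqueous medium take over, as well as palladium hydride isomerisation of the new alkene into conjugation with ring B or ionisation of the aryl prenyl ethers by zerovalent palladium. The fallback forms the C–C bond without palladium or base by SN2 substitution with an organocopper reagent; it sets out from bromide 19 and returns at 21. Bromide 19 would be treated at −78→−30 °C in THF with bromomagnesium bis(2-methylprop-1-en-1-yl)cuprate F12, made from 2-methylprop-1-enylmagnesium bromide (2 equiv) and CuBr·SMe2, which should give 21 directly; the hindered ring A ester should tolerate the cuprate at this temperature.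

**Further compounds**

F1 | step 8 | methyl 4-{2-(methoxycarbonyl)-3-[(3-methylbut-2-en-1-yl)oxy]phenoxy}-3-oxobutanoate | COC(=O)CC(=O)COc1cccc(OCC=C(C)C)c1C(=O)OC
F2 | step 8 | methyl 4-{2-(methoxycarbonyl)-3-[(3-methylbut-2-en-1-yl)oxy]phenoxy}-3-(trimethylsilyloxy)but-2-enoate (mixture of alkene isomers) | COC(=O)C=C(COc1cccc(OCC=C(C)C)c1C(=O)OC)O[Si](C)(C)C
F3 | step 8 | methyl 2-{[(1Z)-4-methoxy-2,4-bis(trimethylsilyloxy)buta-1,3-dien-1-yl]oxy}-6-[(3-methylbut-2-en-1-yl)oxy]benzoate (ketene acetal geometry not fixed) | COC(=O)c1c(OCC=C(C)C)cccc1O/C=C(\O[Si](C)(C)C)C=C(OC)O[Si](C)(C)C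
F4 | step 8 | methyl 2-{[6-[(tert-butyldimethylsilyloxy)methyl]-5-formyl-4-methoxy-2,4-bis(trimethylsilyloxy)cyclohexa-2,5-dien-1-yl]oxy}-6-[(3-methylbut-2-en-1-yl)oxy]benzoate (mixture of stereoisomers, not isolated) | COC(=O)c1c(OCC=C(C)C)cccc1OC1C(O[Si](C)(C)C)=CC(OC)(O[Si](C)(C)C)C(C=O)=C1CO[Si](C)(C)C(C)(C)C
F5 | step 8 | methyl 2-{2-[(tert-butyldimethylsilyloxy)methyl]-3-formyl-4,6-dihydroxyphenoxy}-6-[(3-methylbut-2-en-1-yl)oxy]benzoate | COC(=O)c1c(OCC=C(C)C)cccc1Oc1c(O)cc(O)c(C=O)c1CO[Si](C)(C)C(C)(C)C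
F6 | step 8 | methyl 2-{2-[(tert-butyldimethylsilyloxy)methyl]-3-formyl-4-hydroxy-6-[(3-methylbut-2-en-1-yl)oxy]phenoxy}-6-[(3-methylbut-2-en-1-yl)oxy]benzoate | COC(=O)c1c(OCC=C(C)C)cccc1Oc1c(OCC=C(C)C)cc(O)c(C=O)c1CO[Si](C)(C)C(C)(C)C
F7 | step 11 | methyl 2-{2-[(tert-butyldimethylsilyloxy)methyl]-6-[(2,2-dimethylpropanoyl)oxy]-3-formyl-4-methoxyphenoxy}-6-[(3-methylbut-2-en-1-yl)oxy]benzoate | COC(=O)c1c(OCC=C(C)C)cccc1Oc1c(OC(=O)C(C)(C)C)cc(OC)c(C=O)c1CO[Si](C)(C)C(C)(C)C
F8 | step 11 | methyl 2-{2-[(tert-butyldimethylsilyloxy)methyl]-6-[(2,2-dimethylpropanoyl)oxy]-3-(hydroxymethyl)-4-methoxyphenoxy}-6-[(3-methylbut-2-en-1-yl)oxy]benzoate | COC(=O)c1c(OCC=C(C)C)cccc1Oc1c(OC(=O)C(C)(C)C)cc(OC)c(CO)c1CO[Si](C)(C)C(C)(C)C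
F9 | step 11 | methyl 2-{3-(bromomethyl)-2-[(tert-butyldimethylsilyloxy)methyl]-6-[(2,2-dimethylpropanoyl)oxy]-4-methoxyphenoxy}-6-[(3-methylbut-2-en-1-yl)oxy]benzoate | COC(=O)c1c(OCC=C(C)C)cccc1Oc1c(OC(=O)C(C)(C)C)cc(OC)c(CBr)c1CO[Si](C)(C)C(C)(C)C
F10 | step 11 | methyl 2-{2-[(tert-butyldimethylsilyloxy)methyl]-6-[(2,2-dimethylpropanoyl)oxy]-4-methoxy-3-(3-methylbut-2-en-1-yl)phenoxy}-6-[(3-methylbut-2-en-1-yl)oxy]benzoate | COC(=O)c1c(OCC=C(C)C)cccc1Oc1c(OC(=O)C(C)(C)C)cc(OC)c(CC=C(C)C)c1CO[Si](C)(C)C(C)(C)C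
F11 | step 11 | methyl 2-{2-[(tert-butyldimethylsilyloxy)methyl]-6-hydroxy-4-methoxy-3-(3-methylbut-2-en-1-yl)phenoxy}-6-[(3-methylbut-2-en-1-yl)oxy]benzoate | COC(=O)c1c(OCC=C(C)C)cccc1Oc1c(O)cc(OC)c(CC=C(C)C)c1CO[Si](C)(C)C(C)(C)C
F12 | step 12 | bromomagnesium bis(2-methylprop-1-en-1-yl)cuprate | CC(C)=C[Cu-]C=C(C)C.[Mg+]Br
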